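## Structural features

The target is a C–O–C biflavonoid: a (2S)-flavanone (naringenin unit, rings A and C plus a 4-hydroxyphenyl ring B) whose C6 carries an oxygen that is at the same time the 4'-oxygen of a flavone (apigenin unit). The ether carbon C6 lies between the C5 and C7 hydroxyls and para to C8a–O1, so flavanone ring A is a 1,2,3,5-tetraoxygenated benzene with one free CH (C8) and one acyl-bearing carbon (C4a). There is one stereocentre, C2 (S): benzylic, attached to O1 and β to the C4 ketone. Base opens ring C by retro-oxa-Michael reaction to a 2'-hydroxychalcone, which can re-close through either ortho oxygen; the configuration at C2 and the 6- versus 8-aryloxy constitution are therefore lost by the same process. Fragile groups are the flavanone (base, hot strong acid), five phenols, and the flavone C2=C3 bond towards reduction. The real difficulty is threefold: an aryl ether at a di-ortho-oxygenated, electron-rich carbon, unambiguous placement of O1 para to that ether, and C2 as a single enantiomer in a ring that must never open. The key step exploits an atom-for-atom mapping: C5–C6–C7–C8 of ring A (O, OAr, O, H) is the C1–C4 chain of a 2-aryloxyacetoacetate, and C4a=C8a with its O1 and C4=O is the C5=C6 enol-ether bond of a 2-aryl-2,3-dihydro-4H-pyran-4-one. Ring A can therefore be made last by a [4+2] benzannulation that joins the two halves, with the ether oxygen attached beforehand at an sp3 carbon and C2 set beforehand in a monocyclic pyranone.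

## Logic of the disconnections

**19 ⇒ 18.** Cut: three O–CH2Ph bonds (O4' of flavanone ring B, O5 and O7 of the flavone). Reason: one neutral operation frees all phenols that had to be silent earlier. Gain: the last step forms no skeletal bond. Demand: no base (C2, O1–C8a), no saturation of the flavone C2=C3 bond, no cleavage of the benzylic C2–O1 bond.

**18 ⇒ 9 + 15 (key).** Cut: C4a–C5 and C8–C8a of flavanone ring A. Reason: these two bonds separate the molecule into the complete flavone half, already carrying the ether oxygen on a four-carbon chain (9), and a monocyclic pyranone holding the only stereocentre and the O1–C8a bond (15). Gain: the hindered aryl ether is never formed on an arene, the 6- versus 8-aryloxy question is settled by which carbons pair, and no chalcone appears at any stage. Demand: one regiochemical sense of a [4+2] addition, aromatization by loss of the sulfur group and not of O1, and neutral conditions throughout. In one sentence: ring A of the flavanone is closed last by a Diels–Alder benzannulation of 9 onto the sulfinyl-activated enol-ether bond of 15.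

**15 ⇒ 14 ⇒ 13.** Cut: S–O, then C5–S of the pyranone. Reason: the sulfinyl group is a traceless activator; it makes the vinylogous ester a dienophile and supplies the oxidation level of an alkyne by later syn-elimination. Gain: 13 is a simple enone. Demand: substitution at C5 only, and no base strong enough to expel O1 from C2 by β-elimination.

**13 ⇒ 10 + 11.** Cut: C2–C3 and O1–C6 of the pyranone. Reason: a catalytic asymmetric hetero-Diels–Alder reaction sets C2 from two achiral commercial compounds. Gain: the stereocentre is made in the smallest possible ring, far from any phenol. Demand: face selectivity on an electron-rich aromatic aldehyde.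

**9 ⇒ 8.** Cut: two O–Si bonds. Reason: the β-keto ester is the stable, storable form of the diene. Demand: double enolization that tolerates the flavone and the benzyl ethers.

**8 ⇒ 6 + 7.** Cut: the bond between the ether oxygen and C2 of the butanoate chain (the future C6 of ring A). Reason: this is the diaryl ether bond of the target, made here by SN2 at an sp3 carbon, where the congestion and electron richness of the future arene play no part. Gain: a commercial four-carbon unit. Demand: O-alkylation, and 6 must carry the 4'-OH as its only free phenol.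

**6 ⇒ 4 (through 5).** Cut: O1–C2 of the flavone, and the acetal O–C bond at O4'. Reason: oxidative cyclization of a 2'-hydroxychalcone gives the flavone oxidation level directly. Demand: benzyl ethers must survive; the acetal must be removed selectively.

**4 ⇒ 2 + 3.** Cut: Cα=Cβ of the enone. Reason: crossed aldol condensation of a methyl ketone and a non-enolizable aldehyde.

**2 ⇒ 1.** Cut: two O–benzyl bonds. Reason: the chelated hydroxyl of 1 stays free and becomes O1 of the flavone.

## Other disconnections considered

Alternative 1: Cut the aryl ether bond on the flavone side and O1–C2 of the flavanone. Forward: SNAr of a hindered 3-hydroxy-2,4,6-trialkoxyacetophenone on a 4-fluorobenzaldehyde gives diaryl ether A1, each carbonyl is then elaborated through a chalcone, and the last one, A2, closes by oxa-Michael addition. Ground for rejection: A2 has two free ortho hydroxyls, so closure can give the 6- or the 8-aryloxy flavanone. The closure is also a reversible addition with no inherent control at C2, and any base used later reopens it. The chosen plan fixes O1–C8a before ring A exists and never passes through a chalcone on the flavanone side.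

Alternative 2: Cut C2–C1' of the flavanone. Forward: palladium-catalysed asymmetric conjugate addition of a 4-alkoxyphenylboronic acid to 6-aryloxychromone A3. Ground for rejection: the stereocentre is addressed well, but A3 itself needs an Ullmann-type coupling at a di-ortho-alkoxy aryl iodide, the very bond formation the chosen plan avoids. A3 is also an electron-rich, weakly electrophilic acceptor, and the route is longer by several protecting-group and halogenation steps.

Alternative 3: Cut C6–O with reversed polarity, ring A being carried as a non-aromatic 1,3-dione. Forward: Rh2(OAc)4-catalysed O–H insertion of 6 into the carbenoid from diazo dione A4 gives A5, which is aromatized late by loss of methanol to the symmetric resorcinol A6. Ground for rejection: the step solves only the ether. A6 must still be acylated and closed through a chalcone, which brings back both the regiochemical and the stereochemical problem. A4 is also one elimination away from an arene and is expected to be hard to prepare and to diazotize.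

Key step: step 9

Assumption: with Ti(OiPr)4 and (S)-H8-BINOL the diene is taken to add to the Si face of aromatic aldehydes, which gives (S) at C2 of 13; should the sense be the opposite, the (R)-ligand is used and nothing else changes.

## Route

Step 1
Reactants: 1 1-(2,4,6-trihydroxyphenyl)ethan-1-one
Product: 2 1-[2,4-bis(benzyloxy)-6-hydroxyphenyl]ethan-1-one
Conditions: BnBr (2.1 equiv), K2CO3, DMF, 0 °C → rt
Reagents that add atoms: benzyl bromide, BrCc1ccccc1
Why: Williamson ether synthesis; the hydroxyl hydrogen-bonded to the acetyl carbonyl is the least nucleophilic, so the other two should react first and one ortho hydroxyl is kept for the chromone closure.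

Step 2
Reactants: 2 1-[2,4-bis(benzyloxy)-6-hydroxyphenyl]ethan-1-one; 3 4-(methoxymethoxy)benzaldehyde
Product: 4 (E)-1-[2,4-bis(benzyloxy)-6-hydroxyphenyl]-3-[4-(methoxymethoxy)phenyl]prop-2-en-1-one
Conditions: KOH (aq), EtOH/THF, rt
Reagents that add atoms: none
Why: Claisen–Schmidt condensation of a methyl ketone with a non-enolizable aldehyde; dehydration of the aldol should give the conjugated (E)-enone, and the acetal and benzyl ethers are inert to hydroxide.

Step 3
Reactants: 4 (E)-1-[2,4-bis(benzyloxy)-6-hydroxyphenyl]-3-[4-(methoxymethoxy)phenyl]prop-2-en-1-one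
Product: 6 5,7-bis(benzyloxy)-2-(4-hydroxyphenyl)-4H-chromen-4-one, via MOM flavone 5 (not isolated)
Conditions: I2 (10 mol %), DMSO, 130 °C; then 3 M HCl in MeOH, 50 °C
Reagents that add atoms: none
Why: Iodine-catalysed oxidative cyclization of a 2'-hydroxychalcone (oxa-Michael closure, then dehydrogenation with DMSO as terminal oxidant) should give the flavone; acid methanolysis of the aryl methoxymethyl acetal then frees the 4'-hydroxyl while the benzyl ethers remain.

Step 4
Reactants: 6 5,7-bis(benzyloxy)-2-(4-hydroxyphenyl)-4H-chromen-4-one; 7 methyl 2-chloro-3-oxobutanoate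
Product: 8 methyl 2-{4-[5,7-bis(benzyloxy)-4-oxo-4H-chromen-2-yl]phenoxy}-3-oxobutanoate (racemic, keto–enol mixture)
Conditions: K2CO3, acetone, 50 °C
Reagents that add atoms: none
Why: SN2 O-alkylation of the only free phenoxide by an α-chloro-β-keto ester, a standard entry to 2-aryloxyacetoacetates; the new sp3 centre is of no consequence because it becomes sp2 in step 5.

Step 5
Reactants: 8 methyl 2-{4-[5,7-bis(benzyloxy)-4-oxo-4H-chromen-2-yl]phenoxy}-3-oxobutanoate
Product: 9 5,7-bis(benzyloxy)-2-(4-{[1-methoxy-1,3-bis(trimethylsilyloxy)buta-1,3-dien-2-yl]oxy}phenyl)-4H-chromen-4-one (mixture of ketene-acetal geometric isomers)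
Conditions: TMSOTf (2.3 equiv), Et3N (3 equiv), Et2O/CH2Cl2, 0 °C → rt; filtered under argon, used crude
Reagents that add atoms: trimethylsilyl trifluoromethanesulfonate, C[Si](C)(C)OS(=O)(=O)C(F)(F)F
Why: Double soft enolization with O-silylation of a β-keto ester, the usual way to 1-alkoxy-1,3-bis(silyloxy)butadienes; no strong base touches the flavone, and benzyl ethers are stable to silyl triflate and amine.

Step 6
Reactants: 10 4-(benzyloxy)benzaldehyde; 11 (E)-1-methoxy-3-(trimethylsilyloxy)buta-1,3-diene
Product: 13 (2S)-2-[4-(benzyloxy)phenyl]-2,3-dihydro-4H-pyran-4-one, via aldol adduct 12 (not isolated)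
Conditions: Ti(OiPr)4 (10 mol %), (S)-H8-BINOL (11 mol %), 4 Å MS, toluene, 0 °C; then CF3CO2H, CH2Cl2, 0 °C
Reagents that add atoms: none
Why: Catalytic asymmetric hetero-Diels–Alder reaction, run as a Mukaiyama aldol addition followed by acid-induced cyclization with loss of methanol; the chiral titanium bis(naphtholate) shields one face of the bound aldehyde so that the diene terminus adds to the Si face, which sets (S) at C2, the only stereocentre of the target.

Step 7
Reactants: 13 (2S)-2-[4-(benzyloxy)phenyl]-2,3-dihydro-4H-pyran-4-one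
Product: 14 (2S)-2-[4-(benzyloxy)phenyl]-5-(phenylsulfanyl)-2,3-dihydro-4H-pyran-4-one
Conditions: PhSSPh (0.55 equiv), SO2Cl2 (0.55 equiv), CH2Cl2, 0 °C; then 13, pyridine, CH2Cl2, −78 → 0 °C
Reagents that add atoms: benzenesulfenyl chloride, ClSc1ccccc1 (made in the flask from diphenyl disulfide, c1ccc(cc1)SSc1ccccc1, and sulfuryl chloride)
Why: Electrophilic α-sulfenylation of a β-alkoxy enone: the enol-ether carbon C5 attacks sulfur, the oxocarbenium ion at C6 is stabilized by O1, and loss of the C5 proton to pyridine restores the enone; C2 is not involved and the mild base should not open the ring.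

Step 8
Reactants: 14 (2S)-2-[4-(benzyloxy)phenyl]-5-(phenylsulfanyl)-2,3-dihydro-4H-pyran-4-one
Product: 15 (2S)-2-[4-(benzyloxy)phenyl]-5-(phenylsulfinyl)-2,3-dihydro-4H-pyran-4-one (mixture of epimers at sulfur)
Conditions: mCPBA (1.0 equiv), CH2Cl2, −78 → −30 °C
Reagents that add atoms: 3-chloroperoxybenzoic acid, OOC(=O)c1cccc(Cl)c1
Why: Peracid oxidation of a sulfide to the sulfoxide with one equivalent at low temperature; the doubly acceptor-substituted C5=C6 bond is too electron-poor to be epoxidized, and the configuration at sulfur is irrelevant because sulfur is lost in step 9.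

Step 9
Reactants: 9 5,7-bis(benzyloxy)-2-(4-{[1-methoxy-1,3-bis(trimethylsilyloxy)buta-1,3-dien-2-yl]oxy}phenyl)-4H-chromen-4-one; 15 (2S)-2-[4-(benzyloxy)phenyl]-5-(phenylsulfinyl)-2,3-dihydro-4H-pyran-4-one
Product: 18 (2S)-2-[4-(benzyloxy)phenyl]-6-{4-[5,7-bis(benzyloxy)-4-oxo-4H-chromen-2-yl]phenoxy}-5,7-dihydroxy-2,3-dihydro-4H-chromen-4-one, via cycloadduct 16 (not isolated), via silyl ether 17 (not isolated)
Conditions: 9 (1.0 equiv), 15 (1.2 equiv), 4 Å MS, toluene, 25 °C then 70 °C; then 1 M HCl (aq), THF, 0 °C
Reagents that add atoms: none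
Why: Normal-demand Diels–Alder addition of the electron-rich diene 9 to the C5=C6 bond of 15, which is activated geminally at C5 by the ketone and the sulfinyl group: the CH2 terminus of the diene bonds to C6 (the enone β-carbon, future C8a) and the ketene-acetal carbon bonds to C5 (future C4a), giving 16. Because addition to the cyclic alkene is suprafacial, the sulfinyl group at C4a is cis to the hydrogen at C8a, so thermal syn-elimination of benzenesulfenic acid forms the C4a=C8a bond without base; loss of methoxytrimethylsilane from the mixed ketal at C5 and enolization then give phenol 17, whose silyl ether is cleaved on acidic work-up. The closest known reaction type is the Diels–Alder/elimination benzannulation of 1,1,3-trioxygenated butadienes with halo- or sulfinyl-quinones and with 3-sulfinylchromones. Ring A is closed by a [4+2] cycloaddition that forms C4a–C5 and C8–C8a and is then aromatized by two eliminations. No new stereocentre survives: C4a, C5, C8a and sulfur in 16 are all erased, so endo/exo and facial selectivity do not matter, and C2 is a spectator three atoms from the reacting bond. The selectivity needed is regiochemical and is secured by matching the most nucleophilic diene terminus with the β-carbon of the enone, which puts the hydroxyl next to the carbonyl (C5) and the aryloxy group at C6. Elimination of sulfur and not of O1 is secured by the intramolecular syn pathway and by the quaternary C4a, which offers no enolate-driven route to expel O1. Since O1–C8a is carried in from 15 the 8-aryloxy isomer cannot form, and since no base is present the flavanone cannot open to a chalcone.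

Step 10
Reactants: 18 (2S)-2-[4-(benzyloxy)phenyl]-6-{4-[5,7-bis(benzyloxy)-4-oxo-4H-chromen-2-yl]phenoxy}-5,7-dihydroxy-2,3-dihydro-4H-chromen-4-one
Product: 19 (2S)-6-[4-(5,7-dihydroxy-4-oxo-4H-chromen-2-yl)phenoxy]-5,7-dihydroxy-2-(4-hydroxyphenyl)-2,3-dihydro-4H-chromen-4-one
Conditions: H2 (1 atm), Pd/C (10 wt % Pd), EtOAc/MeOH, rt
Reagents that add atoms: none
Why: Catalytic hydrogenolysis of three aryl benzyl ethers under neutral conditions; O-benzyl cleavage should be much faster than reduction of the flavone C2=C3 bond or hydrogenolysis of the cyclic C2–O1 bond, and no base is present to touch C2.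

## Compound list

1 | 1-(2,4,6-trihydroxyphenyl)ethan-1-one | CC(=O)c1c(O)cc(O)cc1O | starting material
2 | 1-[2,4-bis(benzyloxy)-6-hydroxyphenyl]ethan-1-one | CC(=O)c1c(O)cc(OCc2ccccc2)cc1OCc1ccccc1 | intermediate
3 | 4-(methoxymethoxy)benzaldehyde | COCOc1ccc(C=O)cc1 | starting material
4 | (E)-1-[2,4-bis(benzyloxy)-6-hydroxyphenyl]-3-[4-(methoxymethoxy)phenyl]prop-2-en-1-one | O=C(/C=C/c1ccc(OCOC)cc1)c1c(O)cc(OCc2ccccc2)cc1OCc1ccccc1 | intermediate
5 | 5,7-bis(benzyloxy)-2-[4-(methoxymethoxy)phenyl]-4H-chromen-4-one | COCOc1ccc(cc1)-c1cc(=O)c2c(OCc3ccccc3)cc(OCc3ccccc3)cc2o1 | intermediate (not isolated)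
6 | 5,7-bis(benzyloxy)-2-(4-hydroxyphenyl)-4H-chromen-4-one | Oc1ccc(cc1)-c1cc(=O)c2c(OCc3ccccc3)cc(OCc3ccccc3)cc2o1 | intermediate
7 | methyl 2-chloro-3-oxobutanoate | COC(=O)C(Cl)C(C)=O | starting material
8 | methyl 2-{4-[5,7-bis(benzyloxy)-4-oxo-4H-chromen-2-yl]phenoxy}-3-oxobutanoate (racemic) | COC(=O)C(Oc1ccc(cc1)-c1cc(=O)c2c(OCc3ccccc3)cc(OCc3ccccc3)cc2o1)C(C)=O | intermediate
9 | 5,7-bis(benzyloxy)-2-(4-{[1-methoxy-1,3-bis(trimethylsilyloxy)buta-1,3-dien-2-yl]oxy}phenyl)-4H-chromen-4-one (geometric isomers at the ketene acetal) | C=C(O[Si](C)(C)C)C(Oc1ccc(cc1)-c1cc(=O)c2c(OCc3ccccc3)cc(OCc3ccccc3)cc2o1)=C(OC)O[Si](C)(C)C | intermediate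
10 | 4-(benzyloxy)benzaldehyde | O=Cc1ccc(OCc2ccccc2)cc1 | starting material
11 | (E)-1-methoxy-3-(trimethylsilyloxy)buta-1,3-diene | CO/C=C/C(=C)O[Si](C)(C)C | starting material
12 | (1E,5S)-5-[4-(benzyloxy)phenyl]-1-methoxy-5-(trimethylsilyloxy)pent-1-en-3-one | CO/C=C/C(=O)C[C@@H](c1ccc(OCc2ccccc2)cc1)O[Si](C)(C)C | intermediate (not isolated)
13 | (2S)-2-[4-(benzyloxy)phenyl]-2,3-dihydro-4H-pyran-4-one | O=C1C[C@@H](c2ccc(OCc3ccccc3)cc2)OC=C1 | intermediate
14 | (2S)-2-[4-(benzyloxy)phenyl]-5-(phenylsulfanyl)-2,3-dihydro-4H-pyran-4-one | O=C1C[C@@H](c2ccc(OCc3ccccc3)cc2)OC=C1Sc1ccccc1 | intermediate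
15 | (2S)-2-[4-(benzyloxy)phenyl]-5-(phenylsulfinyl)-2,3-dihydro-4H-pyran-4-one (epimers at sulfur) | O=C1C[C@@H](c2ccc(OCc3ccccc3)cc2)OC=C1S(=O)c1ccccc1 | intermediate
16 | (2S)-2-[4-(benzyloxy)phenyl]-6-{4-[5,7-bis(benzyloxy)-4-oxo-4H-chromen-2-yl]phenoxy}-5-methoxy-4a-(phenylsulfinyl)-5,7-bis(trimethylsilyloxy)-2,3,4a,5,8,8a-hexahydro-4H-chromen-4-one (cis ring fusion; mixture at C4a, C5, C8a and sulfur) | O=C1C[C@@H](c2ccc(OCc3ccccc3)cc2)OC2CC(O[Si](C)(C)C)=C(Oc3ccc(cc3)-c3cc(=O)c4c(OCc5ccccc5)cc(OCc5ccccc5)cc4o3)C(OC)(O[Si](C)(C)C)C12S(=O)c1ccccc1 | intermediate (not isolated)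
17 | (2S)-2-[4-(benzyloxy)phenyl]-6-{4-[5,7-bis(benzyloxy)-4-oxo-4H-chromen-2-yl]phenoxy}-5-hydroxy-7-(trimethylsilyloxy)-2,3-dihydro-4H-chromen-4-one | O=C1C[C@@H](c2ccc(OCc3ccccc3)cc2)Oc2cc(O[Si](C)(C)C)c(Oc3ccc(cc3)-c3cc(=O)c4c(OCc5ccccc5)cc(OCc5ccccc5)cc4o3)c(O)c21 | intermediate (not isolated)
18 | (2S)-2-[4-(benzyloxy)phenyl]-6-{4-[5,7-bis(benzyloxy)-4-oxo-4H-chromen-2-yl]phenoxy}-5,7-dihydroxy-2,3-dihydro-4H-chromen-4-one | O=C1C[C@@H](c2ccc(OCc3ccccc3)cc2)Oc2cc(O)c(Oc3ccc(cc3)-c3cc(=O)c4c(OCc5ccccc5)cc(OCc5ccccc5)cc4o3)c(O)c21 | intermediate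
19 | (2S)-6-[4-(5,7-dihydroxy-4-oxo-4H-chromen-2-yl)phenoxy]-5,7-dihydroxy-2-(4-hydroxyphenyl)-2,3-dihydro-4H-chromen-4-one | O=C1C[C@@H](c2ccc(O)cc2)Oc2cc(O)c(Oc3ccc(-c4cc(=O)c5c(O)cc(O)cc5o4)cc3)c(O)c21 | target

## Step count and least certain steps

Total steps: 10. Longest linear sequence: 7 (steps 1, 2, 3, 4, 5, 9, 10); the pyranone branch (steps 6, 7, 8) joins at step 9.

**Step 9 (key step).** What may go wrong:
- The addition may stop after the first C–C bond (a Mukaiyama–Michael adduct), and the resulting α-sulfinyl enolate may then expel O1 and open the pyranone.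
- Silyl transfer from the ketene acetal to the sulfoxide oxygen may start a Pummerer-type reaction.
- Bond formation at the fully substituted ketene-acetal carbon may be slow enough for the diene to be hydrolysed by water formed from the sulfenic acid. The two-temperature protocol (cycloaddition first, elimination after) is meant to limit this.

Fallback (sets out from 6, returns at 19): ring A is taken from a chromone, the ether is made by copper catalysis, and C2 is set last by conjugate arylation. Commercial 5,7-dihydroxy-4H-chromen-4-one is benzylated at O7 (BnBr, K2CO3, acetone) to 7-(benzyloxy)-5-hydroxy-4H-chromen-4-one F1. The chelated 5-hydroxyl directs iodination ([BnNMe3][ICl2], CaCO3, CH2Cl2/MeOH) to C6, giving 7-(benzyloxy)-5-hydroxy-6-iodo-4H-chromen-4-one F2. Benzylation of O5 (BnBr, K2CO3, DMF, 60 °C) gives 5,7-bis(benzyloxy)-6-iodo-4H-chromen-4-one F3. Ullmann-type coupling of F3 with 6 (CuI, picolinic acid, K3PO4, DMSO, 90 °C) gives 5,7-bis(benzyloxy)-6-{4-[5,7-bis(benzyloxy)-4-oxo-4H-chromen-2-yl]phenoxy}-4H-chromen-4-one F4 (the same compound as A3). Asymmetric conjugate addition of 4-(benzyloxy)phenylboronic acid to the unsubstituted C2 of F4 (Pd(OCOCF3)2, the tert-butyl pyridinyloxazoline antipode that delivers 2S, NH4PF6, H2O, ClCH2CH2Cl, 60 °C) gives (2S)-5,7-bis(benzyloxy)-2-[4-(benzyloxy)phenyl]-6-{4-[5,7-bis(benzyloxy)-4-oxo-4H-chromen-2-yl]phenoxy}-2,3-dihydro-4H-chromen-4-one F5; the 2-aryl-substituted flavone unit should be far less reactive. Hydrogenolysis under the conditions of step 10 gives 19.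

**Step 5.** What may go wrong: the second (γ) silylation may be incomplete at the congested tetrasubstituted enol ether, the diene may lose silyl groups on handling, and the silyl triflate may activate the flavone carbonyl towards amine addition.

Fallback (sets out from 8, returns at 9): the enolization is done in two separate stages with a kinetic deprotonation in place of the soft one. TMSCl and Et3N in CH2Cl2 give methyl 2-{4-[5,7-bis(benzyloxy)-4-oxo-4H-chromen-2-yl]phenoxy}-3-(trimethylsilyloxy)but-2-enoate F7, isolated by filtration and evaporation. Deprotonation of its methyl group with LiN(iPr)2 in THF at −78 °C and quenching with TMSCl gives 9; at this temperature the vinylogous ester proton should be removed faster than the flavone is attacked.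

**Step 7.** What may go wrong: chloride may be captured at C6 without re-elimination, a second sulfenylation may occur, and base-induced β-elimination of O1 from C2 may open the ring and erode the configuration on re-closure.

Fallback (sets out from 13, returns at 14): the sulfur is introduced by cross-coupling. α-Iodination (I2, pyridine, CH2Cl2, rt) gives (2S)-2-[4-(benzyloxy)phenyl]-5-iodo-2,3-dihydro-4H-pyran-4-one F6, and C–S coupling with thiophenol (Pd2(dba)3, Xantphos, iPr2NEt, dioxane, 80 °C) gives 14.

**Step 10.** What may go wrong: saturation of the flavone C2=C3 bond, hydrogenolysis of the benzylic C2–O1 bond, or stalling at partly debenzylated stages because of poor solubility.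

Fallback (sets out from 18, returns at 19; no new compound, F0): the cleavage mode is changed from reductive to Lewis-acidic, with BCl3 and pentamethylbenzene as benzyl-cation scavenger in CH2Cl2 at −78 °C, which cannot reduce the flavone and uses no base.

## Further compounds

F1 | step 9 | 7-(benzyloxy)-5-hydroxy-4H-chromen-4-one | O=c1ccoc2cc(OCc3ccccc3)cc(O)c12
F2 | step 9 | 7-(benzyloxy)-5-hydroxy-6-iodo-4H-chromen-4-one | O=c1ccoc2cc(OCc3ccccc3)c(I)c(O)c12
F3 | step 9 | 5,7-bis(benzyloxy)-6-iodo-4H-chromen-4-one | O=c1ccoc2cc(OCc3ccccc3)c(I)c(OCc3ccccc3)c12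
F4 | step 9 | 5,7-bis(benzyloxy)-6-{4-[5,7-bis(benzyloxy)-4-oxo-4H-chromen-2-yl]phenoxy}-4H-chromen-4-one | O=c1ccoc2cc(OCc3ccccc3)c(Oc3ccc(cc3)-c3cc(=O)c4c(OCc5ccccc5)cc(OCc5ccccc5)cc4o3)c(OCc3ccccc3)c12
F5 | step 9 | (2S)-5,7-bis(benzyloxy)-2-[4-(benzyloxy)phenyl]-6-{4-[5,7-bis(benzyloxy)-4-oxo-4H-chromen-2-yl]phenoxy}-2,3-dihydro-4H-chromen-4-one | O=C1C[C@@H](c2ccc(OCc3ccccc3)cc2)Oc2cc(OCc3ccccc3)c(Oc3ccc(cc3)-c3cc(=O)c4c(OCc5ccccc5)cc(OCc5ccccc5)cc4o3)c(OCc3ccccc3)c21
F6 | step 7 | (2S)-2-[4-(benzyloxy)phenyl]-5-iodo-2,3-dihydro-4H-pyran-4-one | O=C1C[C@@H](c2ccc(OCc3ccccc3)cc2)OC=C1I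
F7 | step 5 | methyl 2-{4-[5,7-bis(benzyloxy)-4-oxo-4H-chromen-2-yl]phenoxy}-3-(trimethylsilyloxy)but-2-enoate | COC(=O)C(Oc1ccc(cc1)-c1cc(=O)c2c(OCc3ccccc3)cc(OCc3ccccc3)cc2o1)=C(C)O[Si](C)(C)C
F0 | step 10 | none | none
A1 | alternative 1 | 4-(3-acetyl-2,4,6-trimethoxyphenoxy)benzaldehyde | CC(=O)c1c(OC)cc(OC)c(Oc2ccc(C=O)cc2)c1OC
A2 | alternative 1 | (E)-1-{3-[4-(5,7-dihydroxy-4-oxo-4H-chromen-2-yl)phenoxy]-2,4,6-trihydroxyphenyl}-3-(4-hydroxyphenyl)prop-2-en-1-one | O=C(/C=C/c1ccc(O)cc1)c1c(O)cc(O)c(Oc2ccc(cc2)-c2cc(=O)c3c(O)cc(O)cc3o2)c1O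
A3 | alternative 2 | 5,7-bis(benzyloxy)-6-{4-[5,7-bis(benzyloxy)-4-oxo-4H-chromen-2-yl]phenoxy}-4H-chromen-4-one | O=c1ccoc2cc(OCc3ccccc3)c(Oc3ccc(cc3)-c3cc(=O)c4c(OCc5ccccc5)cc(OCc5ccccc5)cc4o3)c(OCc3ccccc3)c12
A4 | alternative 3 | 2-diazo-5,5-dimethoxycyclohexane-1,3-dione | COC1(OC)CC(=O)C(=[N+]=[N-])C(=O)C1
A5 | alternative 3 | 2-{4-[5,7-bis(benzyloxy)-4-oxo-4H-chromen-2-yl]phenoxy}-5,5-dimethoxycyclohexane-1,3-dione | COC1(OC)CC(=O)C(Oc2ccc(cc2)-c2cc(=O)c3c(OCc4ccccc4)cc(OCc4ccccc4)cc3o2)C(=O)C1
A6 | alternative 3 | 5,7-bis(benzyloxy)-2-[4-(2,6-dihydroxy-4-methoxyphenoxy)phenyl]-4H-chromen-4-one | COc1cc(O)c(Oc2ccc(cc2)-c2cc(=O)c3c(OCc4ccccc4)cc(OCc4ccccc4)cc3o2)c(O)c1
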